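The plan rests on cutting the alkyl C–O bond of the ester, between the carboxylate oxygen and the OCH2 carbon. Since the hydroxyl-bearing C4 of the benzene ring lies opposite C1, which carries the two-carbon chain, all eight carbons can be masked as spiro[2.5]octa-4,7-dien-6-one: C4 becomes the ketone carbon, C1 the spiro atom, the chain carbons the cyclopropane CH2 pair. Hexacosanoic acid, assembled by mixed Kolbe coupling of C17 and C9 radicals, adds to one of these CH2 groups. That single operation makes the ester, cleaves the three-membered ring and rebuilds the arene with its phenol unmasked, so protecting groups and alcohol/phenol discrimination become unnecessary.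

Key step: step 5

Remark: the target is achiral and has no stereogenic double bond, so no step has to set configuration.
Assumption: dienone 9 is never concentrated. Because its solution is freed from salts and titrated before use, its formation is counted as a step of its own.

Step 1
Reactants: 1 stearic acid (octadecanoic acid); 2 methyl hydrogen sebacate (10-methoxy-10-oxodecanoic acid)
Product: 3 methyl hexacosanoate
Conditions: 1 (1 equiv), 2 (3 equiv), NaOMe (5 mol% of total CO2H), MeOH–hexane 4:1, undivided cell under a condenser, two smooth Pt foils, about 0.2 A/cm2, polarity reversed every few minutes, 40–45 °C, until faintly alkaline; evaporation, warm heptane/water partition; SiO2 (heptane, then heptane–EtOAc); recrystallisation (acetone)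
Reagents that add atoms: none
Why: Mixed Kolbe electrolysis, in which one-electron oxidation and decarboxylation of both carboxylates at Pt under high current density give a dense surface layer of heptadecyl and 8-(methoxycarbonyl)octyl radicals whose cross-combination forms C9–C10 of the acyl chain; the excess of 2 channels most heptadecyl radicals into the mixed product, the methyl ester is inert at the anode, hexane and polarity reversal keep waxy products off the electrodes, and the symmetrical coupling products differ from 3 by a whole ester group in polarity and so should separate on SiO2.

Step 2
Reactants: 3 methyl hexacosanoate
Product: 5 hexacosanoic acid, via potassium hexacosanoate 4 (not isolated)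
Conditions: KOH (3 equiv), EtOH–THF–H2O 4:4:1, reflux; volatiles removed; 2 M HCl–toluene, 60 °C; toluene layer washed and cooled to crystallise 5; azeotropic drying (toluene, water separator) directly before step 5
Reagents that add atoms: potassium hydroxide, [K+].[OH-]
Why: Saponification by acyl-oxygen cleavage, driven to completion by formation of carboxylate 4; THF keeps the waxy ester dissolved, no other functional group is present, and liberating the acid in a water–toluene two-phase system after removal of the alcohol excludes re-esterification and occluded soap.

Step 3
Reactants: 6 tyrosol, 4-(2-hydroxyethyl)phenol
Product: 7 4-(2-bromoethyl)phenol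
Conditions: 48% aq HBr (6 equiv), 90 °C, 3 h; extraction (MTBE), aqueous wash; recrystallisation (toluene–heptane)
Reagents that add atoms: hydrogen bromide, Br
Why: Acid-mediated nucleophilic substitution, bromide displacing the protonated primary hydroxyl in an SN2 process (aryl assistance is possible and degenerate), while the phenolic C(sp2)–O bond cannot be substituted, so only the side-chain oxygen is exchanged.

Step 4
Reactants: 7 4-(2-bromoethyl)phenol
Product: 9 spiro[2.5]octa-4,7-dien-6-one, via potassium 4-(2-bromoethyl)phenolate 8 (not isolated)
Conditions: KOtBu (0.98 equiv, 1.0 M in THF), dry THF (0.03 M), −40 °C, then 0 °C until 8 is consumed; cold filtration under Ar through basic Al2O3; filtrate held at −30 °C, titrated by quantitative 1H NMR, used within hours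
Reagents that add atoms: potassium tert-butoxide, CC(C)(C)[O-].[K+] (gives only the K+ of 8; no atom of it stays in 9)
Why: Ar1-3 participation, a known dearomatising spirocyclisation of 4-(2-haloethyl)phenolates in which the ring carbon para to O− displaces bromide in a 3-exo-tet C-alkylation; deprotonation at −40 °C before ring closure sets in avoids free phenol or surplus base beside 9, high dilution favours the unimolecular closure over attack of 8 on 9, precipitation of KBr removes the only good external nucleophile, and the Al2O3 pad strips salts and residual 7 to leave a neutral solution.

Step 5
Reactants: 9 spiro[2.5]octa-4,7-dien-6-one; 5 hexacosanoic acid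
Product: 10 2-(4-hydroxyphenyl)ethyl hexacosanoate
Conditions: 5 (3 equiv), dry toluene (about 0.15 M; 50 °C is needed to keep 5 dissolved), Ar; cold THF solution of 9 (1 equiv) added beneath the surface over 3 h; 50 °C, 1 h more; evaporation; warm CHCl3 through aminopropyl-bonded SiO2 (retains 5, recovered with 2% AcOH in THF); recrystallisation (acetone)
Reagents that add atoms: none
Why: Hydrogen bonding or proton transfer from 5 to the carbonyl oxygen of 9 polarises the cross-conjugated dienone towards a 4-hydroxyphenonium-like species, and a carboxyl oxygen of a second molecule of 5 attacks one cyclopropane CH2 from the rear in an SN2-like homoconjugate (homo-Michael) addition, so that the spiro C–CH2 bond breaks as the O–CH2 bond forms. Release of cyclopropane strain together with recovery of the benzene ring should make the addition irreversible and deliver the phenol unmasked. The closest known reaction type is the acid-promoted solvolytic opening of spiro[2.5]octadienones by carboxylic acids, alcohols and hydrogen halides, which is the reverse of Ar1-3 participation and the alkylation mode of cyclopropylcyclohexadienone natural products, so only the acid partner is new. No ring is closed (the three-membered ring opens and the six-membered ring becomes aromatic) and no stereocentre is created. The selectivity needed is alkylation of the carboxyl oxygen rather than of the phenol of 10, of tert-butanol or of water, and it is secured by the roughly five pKa units between 5 and a phenol, so that only 5 both activates 9 and furnishes a competent nucleophile, reinforced by slow addition of 9 into a threefold excess of azeotropically dried 5 and by the bulk of tert-butanol. The two cyclopropane CH2 groups are related by symmetry, so no regiochemical question arises.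

Compound list
1 | stearic acid (octadecanoic acid) | CCCCCCCCCCCCCCCCCC(=O)O | starting material
2 | methyl hydrogen sebacate (10-methoxy-10-oxodecanoic acid) | COC(=O)CCCCCCCCC(=O)O | starting material
3 | methyl hexacosanoate | CCCCCCCCCCCCCCCCCCCCCCCCCC(=O)OC | intermediate
4 | potassium hexacosanoate | CCCCCCCCCCCCCCCCCCCCCCCCCC(=O)[O-].[K+] | intermediate
5 | hexacosanoic acid | CCCCCCCCCCCCCCCCCCCCCCCCCC(=O)O | intermediate
6 | tyrosol, 4-(2-hydroxyethyl)phenol | OCCc1ccc(O)cc1 | starting material
7 | 4-(2-bromoethyl)phenol | BrCCc1ccc(O)cc1 | intermediate
8 | potassium 4-(2-bromoethyl)phenolate | [K+].[O-]c1ccc(CCBr)cc1 | intermediate
9 | spiro[2.5]octa-4,7-dien-6-one | O=C1C=CC2(CC2)C=C1 | intermediate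
10 | 2-(4-hydroxyphenyl)ethyl hexacosanoate | CCCCCCCCCCCCCCCCCCCCCCCCCC(=O)OCCc1ccc(O)cc1 | target

Total steps: 5. Longest linear sequence: 3 steps (1 to 3 to 5 to 10, or 6 to 7 to 9 to 10).

Steps most likely to fail

Step 5. The weak acid may activate the dienone only sluggishly in toluene–THF. Alkylation of the phenol set free in the product (chain-growth ether formation), or capture by traces of water or tert-butanol, could then gain ground. Fallback: the ester is made by a Mitsunobu esterification that bypasses 7 to 9 altogether. It sets out from acid 5 and tyrosol 6 (PPh3, diisopropyl azodicarboxylate, THF–toluene, 40 °C). Only the aliphatic hydroxyl forms an alkoxyphosphonium ion, and the carboxylic acid, far more acidic than the phenol, is the partner that is engaged. This is a known chemoselective esterification of phenolic alcohols. It comes back to the route at 10 and makes no new compound (entry F0).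

Step 4. Self-condensation of the strained dienone may erode the titre; it can be started by phenolate, by stray acid or by local concentration during filtration and storage. Base-induced loss of HBr from the side chain is a second drain. Fallback: the separate dienone solution is abandoned in favour of classical carboxylate alkylation. Setting out from 5, Cs2CO3 (0.5 equiv) in warm THF–MeOH followed by evaporation and drying gives cesium hexacosanoate F1. This salt is alkylated with bromide 7 in DMF–THF at 55 °C. The carboxylate is too weak a base to deprotonate the phenol to any extent, and direct SN2 displacement or transient aryl participation lead to the same ester. The path rejoins the route at 10.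

Step 1. Three processes may make throughput and purification poor:
- statistical homocoupling of both radicals
- fouling of the anode by waxy deposits, with collapse of the current density
- drift towards two-electron (Hofer–Moest) oxidation

Fallback: the chain is assembled by polar C18 + C8 coupling instead of radical C17 + C9 coupling. Setting out from 1, LiAlH4 in THF gives octadecan-1-ol F2. Treatment with 48% aq HBr–H2SO4 at reflux gives 1-bromooctadecane F3, and Mg in THF gives octadecylmagnesium bromide F4. Li2CuCl4 (3 mol%) with NMP in THF at 0–20 °C then couples F4 with purchased methyl 8-bromooctanoate (COC(=O)CCCCCCCBr) faster than the Grignard reagent attacks the ester. This is a known copper-catalysed alkyl–alkyl cross-coupling. The path rejoins the route at 3. Small commercial lots of 5 would in addition allow steps 4 and 5 to be scouted before the electrolysis is optimised.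

Further compounds
F0 | step 5 | none | none
F1 | step 4 | cesium hexacosanoate | CCCCCCCCCCCCCCCCCCCCCCCCCC(=O)[O-].[Cs+]
F2 | step 1 | octadecan-1-ol | CCCCCCCCCCCCCCCCCCO
F3 | step 1 | 1-bromooctadecane | CCCCCCCCCCCCCCCCCCBr
F4 | step 1 | octadecylmagnesium bromide | CCCCCCCCCCCCCCCCCC[Mg]Br
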